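## Analysis of the target

Chromone numbering is used for the reduced unit and primed numbers for the aromatic unit. Target 34 joins two 2-(2-phenylethyl)chromones: a 5,6,7,8-tetrahydrochromone with oxygen on every sp3 ring carbon, and a 6′,7′-dioxygenated aromatic chromone bound through O6′ to C5. The four contiguous stereocentres are 5S,6S,7R,8S. The C5 aryloxy group and the C8 hydroxyl lie on one face of the carbocycle and the C6 and C7 hydroxyls on the other (5,6-trans, 6,7-cis, 7,8-trans). The C5–O bond is the weak point: C5 hangs on C4a, so a cation there is stabilised by O1 through C4a=C8a, and loss of the oxygen substituents leads to a fully aromatic chromone. C8–H is vinylogously acidic, and the free 7′-phenol and the two pyranone rings exclude strong bases, hydrides and hard nucleophiles late in the route. The hard part is a secondary alkyl aryl ether at a hindered, ionisable carbon with fixed configuration relative to three hydroxyls; it cannot come from SNAr and is unsafe by substitution on a polyol. The strategy rests on C5 and C8, which flank the C4a=C8a bond in a 1,4 relationship. An aryloxy group on C8 can reach a carbene centre on C5 through a five-membered ring, and a [2,3]-shift of the resulting oxonium ylide through a vinyl group on C8 hands the aryloxy group to C5 while C5–C6 and the carbocycle form.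

## Retrosynthetic reasoning

34 ⇒ 33. Only the 7′-O–benzyl bond is cut. The benzyl ether keeps O6′ and O7′ distinct from 3 onwards and is the one group that comes off under neutral conditions at the end.

33 ⇒ 32 ⇒ 31. The C8–O bond is cut and traced to the 7,8-epoxide 32, because a trans opening at C8 gives the 7,8-trans diol in one operation. The epoxide is traced to the allylic alcohol 31, whose C6 hydroxyl can steer the oxidant to its own face and so fixes C7 and C8 relative to C6.

31 ⇒ 30. The C6–O bond is exchanged for a C6–Si bond. Silicon is an oxygen surrogate that survives the carbene step and is converted with retention, so the configuration of C6 can be set when the ring is closed.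

30 ⇒ 26 (via 29 and 28). The C5–C6 bond and the O–C5 bond are cut and the oxygen is returned to C8. This opens the carbocycle to the oxonium ylide 29, which comes from a carbene centre at C5 (diazo compound 28, tosylhydrazone 26) and an aryl ether at C8. Cutting here, and not at C5–O alone, replaces a substitution at the ionisable C5 by a sigmatropic transfer from C8, where substitution is safe. The same step forms the ring and both C5 and C6. The forward reaction has to beat cyclopropanation and the [1,2]-shift and has to pass the configuration of C8 and the Z geometry on to C5 and C6.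

26 ⇒ 25 ⇒ 24. The hydrazone is made last, because its N–H would compete in the etherification. A free C5 aldehyde next to a free C8 hydroxyl would also close to a lactol, so C5 is carried as a dimethyl acetal. The Z-vinylsilane 25 is traced to the alkynylsilane 24, since syn addition of hydrogen fixes the geometry without ambiguity.

24 ⇒ 23 + 6. The C8–O bond is cut. C8 sits on C8a, the acceptor end of the vinylogous ester, and has no β-hydrogen, so an SN2 etherification with inversion is clean there. 23 ⇒ 18 + 22 cuts the C8–alkyne bond, which a catalytic enantioselective alkynylation of an aldehyde can form.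

18 ⇒ 16 ⇒ 15. The two aldehyde carbons on C4a and C8a must be told apart. In 15 the C5 carbon is the only aldehyde and the C8 carbon is hidden as a styryl group. Acetal formation followed by oxidative cleavage swaps the roles.

15 ⇒ 9 + 13. The pyranone is cut at O1–C8a and C4–C4a. The acylketene 14 (from 9) supplies C2, C3, C4 and O1 with the phenylethyl group. The push-pull enamine 13 supplies C8a and C4a with their two substituents in fixed positions, so no regiochemical choice arises on the ring. 13 ⇒ 12 ⇒ 10 and 9 ⇒ 7 + 8 are standard.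

6 ⇒ 3 + 4 ⇒ 1 + 2. The aromatic chromone is cut at C2′–C3′ and O1′–C2′ (Claisen condensation and cyclodehydration). 3 comes from 1 by alkylation with 2 at the most acidic hydroxyl. 22 ⇒ 19 + 20 makes the alkyne carrier of the silicon.

## Alternatives that were turned down

Alternative 1: Ring B of the aromatic unit is made last by cutting C6′–C7′. In the forward sense, light triggers a Wolff rearrangement of a diazo ketone function on the primed pyranone. The ketene carbon (C7′) then closes onto the enol-ether carbon C6′, which already carries the C5 oxygen, in a thermal six-electron electrocyclisation. Tautomerisation gives A1 with the 7′-hydroxyl free.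
- For: the ether is brought in as an O-vinyl ether of a C5 alcohol, so no substitution at C5 is needed. The 6′-O/7′-OH pattern is automatic and no phenol differentiation is required. Benzannulation through dienylketenes is an established reaction type, so on precedent for the key step this alternative is stronger than the chosen one.
- Against: the key step creates no stereocentre, so all four must be made beforehand on a carbocycle that also carries an acetonide, a methoxymethyl ether and an acid-labile enol ether. Two adjacent carbons of a second pyranone must be dressed with a Z-alkoxyvinyl group and a diazoacetyl group. The photolysis runs in the presence of two cross-conjugated pyranone chromophores, which have photochemistry of their own.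
- Comparison: the route is clearly longer. The chosen strategy offers instead a key step that builds the carbocycle, the ether and two stereocentres at once, with the aromatic unit available in two steps.

Alternative 2: The C5–O6′ bond is treated as a diaryl ether of a 5,8-dioxygenated aromatic chromone, and the temporary C5–O7′ bond of A2 is cut. In the forward sense a hypervalent iodine oxidant attacks the C8 phenol and O7′ adds to the para carbon C5. This closes a five-membered dioxole and turns ring A into a cyclohexadienone.
- For: all precursors are flat aromatics, diaryl ether formation is reliable and oxidative dearomatisation is well known. Up to A2 this alternative is shorter and better precedented than the chosen route.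
- Against: A2 is racemic and holds C5 at the ketal oxidation level. The target then needs reductive cleavage of the C5–O7′ bond in preference to C5–O6′ with control at C5, reduction of the C8 ketone, and a face-selective cis-dihydroxylation of C6=C7 of a cross-conjugated dienone. Nothing in A2 biases these three operations, and absolute configuration has no source.
- Comparison: the chosen strategy is longer to its key step, but it sets C5 and C6 by transfer from a centre made by a catalytic asymmetric reaction.

Alternative 3: The pyranone of the reduced unit is annulated last by cutting C4–C4a and O1–C8a. In the forward sense a thermally released acylketene adds across the C4a=C8a enol-ether bond of a cyclohexene that carries C5 to C8 fully dressed. Loss of the methoxy group from C8a gives the pyranone of A3.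
- For: the annulation is a known reaction type (step 6 of the chosen route uses the same type on a simple partner). The plan is convergent, and the sensitive pyranone appears only at the end. On precedent this alternative is stronger.
- Against: it needs an enantiopure tetra-oxygenated cyclohexanone enol ether in which the aryloxy group has already been installed by substitution at a hindered secondary carbon flanked by oxygen functions. The nucleophilic carbon C4a is shielded by the C5 aryloxy group. Heating to the temperature at which the acylketene forms invites β-elimination towards an aromatic ring. The sequence to the carbocycle is long.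
- Comparison: the chosen strategy makes the C5–O bond by an intramolecular shift, not by substitution, and builds the carbocycle from an achiral pyranone.

Key step: step 14

Notation: Ar = 7-(benzyloxy)-4-oxo-2-(2-phenylethyl)-4H-chromen-6-yl.

Assumption: hydrazone 26 is drawn as its E isomer (the geometry is lost when the diazo group forms), and the ProPhenol antipode in step 10 is whichever one adds the alkynyl group to the Re face of 18, to be confirmed on a Mosher ester of 23.

## Route

Step 1
Reactants: 1 2,4,5-trihydroxyacetophenone; 2 benzyl bromide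
Product: 3 1-[4-(benzyloxy)-2,5-dihydroxyphenyl]ethan-1-one
Conditions: Li2CO3 (1.1 equiv), DMF, 50 °C, argon
Reagents that add atoms: none
Why: Williamson etherification; the 4-hydroxyl is para to the acetyl group and the most acidic, the 2-hydroxyl is hydrogen-bonded to the carbonyl and the 5-hydroxyl is the least acidic, so one equivalent of a weak base should alkylate O4 only.

Step 2
Reactants: 3 1-[4-(benzyloxy)-2,5-dihydroxyphenyl]ethan-1-one; 4 ethyl 3-phenylpropanoate
Product: 6 7-(benzyloxy)-6-hydroxy-2-(2-phenylethyl)-4H-chromen-4-one, via aryl β-diketone 5 (not isolated)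
Conditions: NaH (5 equiv), THF, reflux; then HCl, MeOH, 50 °C
Reagents that add atoms: none
Why: Claisen condensation of the acetophenone enolate (formed beside the two phenoxides) with the ester, then acid-catalysed cyclodehydration of the 2-hydroxyaryl β-diketone to the chromone; the 5-hydroxyl of 3 becomes the free 6-hydroxyl.

Step 3
Reactants: 7 3-phenylpropanoyl chloride; 8 2,2-dimethyl-1,3-dioxane-4,6-dione (Meldrum's acid)
Product: 9 5-(1-hydroxy-3-phenylpropylidene)-2,2-dimethyl-1,3-dioxane-4,6-dione
Conditions: pyridine (2.2 equiv), CH2Cl2, 0 °C to rt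
Reagents that add atoms: none
Why: C-acylation of Meldrum's acid; the enolised acyl derivative is a storable source of the acylketene needed in step 6.

Step 4
Reactants: 10 (E)-4-phenylbut-3-en-2-one
Product: 12 (2Z,4E)-3-chloro-5-phenylpenta-2,4-dienal, via chlorovinyl iminium salt 11 (not isolated)
Conditions: POCl3 (2.5 equiv), DMF, 0 to 50 °C; then ice water
Reagents that add atoms: N,N-dimethylformamide CN(C)C=O; phosphoryl chloride O=P(Cl)(Cl)Cl; water O
Why: Vilsmeier–Haack chloroformylation of a methyl ketone; the methyl group is formylated, the ketone oxygen is exchanged for chlorine and hydrolysis of the iminium salt frees the aldehyde.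

Step 5
Reactants: 12 (2Z,4E)-3-chloro-5-phenylpenta-2,4-dienal
Product: 13 (2E,4E)-3-(morpholin-4-yl)-5-phenylpenta-2,4-dienal
Conditions: morpholine (2.2 equiv), Et2O, 0 °C to rt
Reagents that add atoms: morpholine C1COCCN1
Why: Addition–elimination at the β-carbon of a β-chlorovinyl aldehyde gives the vinylogous formamide; the amine now marks the carbon that will become C8a.

Step 6
Reactants: 9 5-(1-hydroxy-3-phenylpropylidene)-2,2-dimethyl-1,3-dioxane-4,6-dione; 13 (2E,4E)-3-(morpholin-4-yl)-5-phenylpenta-2,4-dienal
Product: 15 4-oxo-6-(2-phenylethyl)-2-[(E)-2-phenylethenyl]-4H-pyran-3-carbaldehyde, via acylketene 14 (not isolated)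
Conditions: 9 (2 equiv), toluene, 90 °C; then TsOH·H2O (cat.), rt
Reagents that add atoms: none
Why: Acylketene–enamine annulation to a 4-pyranone: thermal fragmentation of 9 gives 14, the nucleophilic α-carbon of 13 attacks the ketene carbon and the enol oxygen closes onto the amine-bearing carbon, which then loses morpholine. The enamine fixes the pattern (amine carbon becomes C8a with the styryl group, formyl-bearing carbon becomes C4a); the second equivalent of 9 takes up the released amine.

Step 7
Reactants: 15 4-oxo-6-(2-phenylethyl)-2-[(E)-2-phenylethenyl]-4H-pyran-3-carbaldehyde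
Product: 16 3-(dimethoxymethyl)-6-(2-phenylethyl)-2-[(E)-2-phenylethenyl]-4H-pyran-4-one
Conditions: HC(OMe)3, MeOH, TsOH·H2O (cat.), rt
Reagents that add atoms: trimethyl orthoformate COC(OC)OC
Why: Acid-catalysed acetal formation at the only aldehyde; the orthoformate removes water, and the acetal keeps the future C5 carbon inert through the next five steps.

Step 8
Reactants: 16 3-(dimethoxymethyl)-6-(2-phenylethyl)-2-[(E)-2-phenylethenyl]-4H-pyran-4-one
Product: 18 3-(dimethoxymethyl)-4-oxo-6-(2-phenylethyl)-4H-pyran-2-carbaldehyde, via vicinal diol 17 (not isolated)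
Conditions: OsO4 (2 mol %), NaIO4 (4 equiv), 2,6-lutidine, 1,4-dioxane/H2O, rt
Reagents that add atoms: osmium tetroxide O=[Os](=O)(=O)=O; sodium periodate [Na+].[O-]I(=O)(=O)=O
Why: Lemieux–Johnson cleavage; the styryl bond is the only isolated alkene, the ring double bonds being part of the vinylogous ester, and the buffered medium leaves the acetal intact.

Step 9
Reactants: 19 ethynylmagnesium bromide; 20 dichlorodimethylsilane
Product: 22 ethynyl(dimethyl)(propan-2-yloxy)silane, via chloro(ethynyl)dimethylsilane 21 (not isolated)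
Conditions: 20 (3 equiv), THF, −78 to 0 °C; then iPrOH, Et3N, 0 °C; distillation
Reagents that add atoms: propan-2-ol CC(C)O
Why: Monosubstitution of an excess of the dichlorosilane by the Grignard reagent, then alcoholysis of the remaining Si–Cl bond; the isopropoxy group is what later makes the silane oxidisable.

Step 10
Reactants: 18 3-(dimethoxymethyl)-4-oxo-6-(2-phenylethyl)-4H-pyran-2-carbaldehyde; 22 ethynyl(dimethyl)(propan-2-yloxy)silane
Product: 23 3-(dimethoxymethyl)-2-{(1R)-1-hydroxy-3-[dimethyl(propan-2-yloxy)silyl]prop-2-yn-1-yl}-6-(2-phenylethyl)-4H-pyran-4-one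
Conditions: Me2Zn (3 equiv), ProPhenol (20 mol %, antipode for Re-face addition), Ph3PO (40 mol %), toluene, 0 °C
Reagents that add atoms: none
Why: Catalytic enantioselective addition of an alkynylzinc to an aldehyde; the dinuclear zinc–ProPhenol complex binds both partners and adds the alkynyl group to the Re face, which sets C8 as R. This centre is sacrificial, and its configuration is passed on to C5 and C6 in step 14.

Step 11
Reactants: 23 (1R)-propargylic alcohol; 6 7-(benzyloxy)-6-hydroxy-2-(2-phenylethyl)-4H-chromen-4-one
Product: 24 2-{(1S)-1-(ArO)-3-[dimethyl(propan-2-yloxy)silyl]prop-2-yn-1-yl}-3-(dimethoxymethyl)-6-(2-phenylethyl)-4H-pyran-4-one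
Conditions: PPh3, DIAD, toluene, 0 °C to rt
Reagents that add atoms: none
Why: Mitsunobu etherification with inversion at C8; the carbon is attached to the acceptor end of the vinylogous ester, so ionisation is disfavoured and SN2 is favoured, and it has no β-hydrogen to lose.

Step 12
Reactants: 24 (1S)-propargylic aryl ether
Product: 25 2-{(1S,2Z)-1-(ArO)-3-[dimethyl(propan-2-yloxy)silyl]prop-2-en-1-yl}-3-(dimethoxymethyl)-6-(2-phenylethyl)-4H-pyran-4-one
Conditions: H2 (1 atm), Pd/CaCO3 poisoned with Pb(OAc)2 (Lindlar catalyst), quinoline, EtOAc, rt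
Reagents that add atoms: none
Why: Lindlar semihydrogenation; syn addition of hydrogen to the alkynylsilane gives the Z-vinylsilane, and the benzyl ether, the aryl ethers and both pyranone rings are not touched by the poisoned catalyst at 1 atm.

Step 13
Reactants: 25 (1S,2Z)-vinylsilane acetal
Product: 26 N′-[(E)-(2-{(1S,2Z)-1-(ArO)-3-[dimethyl(propan-2-yloxy)silyl]prop-2-en-1-yl}-4-oxo-6-(2-phenylethyl)-4H-pyran-3-yl)methylidene]-4-methylbenzenesulfonohydrazide
Conditions: TsNHNH2 (1.1 equiv), PPTS (10 mol %), iPrOH/THF, 40 °C
Reagents that add atoms: 4-methylbenzenesulfonohydrazide Cc1ccc(cc1)S(=O)(=O)NN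
Why: Acid-catalysed exchange of the dimethyl acetal for the sulfonylhydrazone; the oxocarbenium ion at the C5 carbon is stabilised by O1 through C4a=C8a, so a pyridinium salt is enough. Isopropanol as solvent keeps the Si–O-isopropyl group in place, and C8 does not ionise because C8a is the acceptor end.

Step 14
Reactants: 26 tosylhydrazone
Product: 30 (5S,6S)-5-(ArO)-6-[dimethyl(propan-2-yloxy)silyl]-2-(2-phenylethyl)-5,6-dihydro-4H-chromen-4-one, via sodium hydrazonide 27 (not isolated), via diazo compound 28 (not isolated), via oxonium ylide 29 (not isolated)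
Conditions: NaH (1.0 equiv), THF, 0 °C; then Rh2(OAc)4 (2 mol %), BnEt3NCl (10 mol %), 1,4-dioxane, 40 °C
Reagents that add atoms: none
Why: Proposed new method: deprotonated 26 loses sulfinate (Bamford–Stevens) to give diazo compound 28, Rh2(OAc)4 turns it into a C5 carbene, and the aryl ether oxygen on C8 adds to it to close the five-membered oxonium ylide 29 (O–C5 bond; the 1,4 relation of C5 and C8 across C4a=C8a makes this a favoured five-ring closure). The ylide carbon C5 then bonds to the silyl-bearing alkene terminus C6 while O–C8 breaks, a suprafacial [2,3]-shift through a bicyclo[2.2.1] transition state shaped like 7-oxanorbornadiene; this closes the six-membered carbocycle in a 6-endo sense (both alkene carbons end up in the ring) and leaves the C7=C8 bond and the aryloxy group on C5. The closest known reactions are the intramolecular formation of five-membered O-aryl oxonium ylides from metal carbenes followed by [2,3]-shift, and ring-expanding [2,3]-shifts of cyclic onium ylides that carry a vinyl group next to the heteroatom; the case in which the allyl unit is part of the ylide ring and the aryl group stays on oxygen is new. C5 is controlled by C8: the vinyl group sits on one face of the ylide ring, C6 can reach C5 only from that face and the oxygen bridge stays on the other, so (S)-C8 gives (S)-C5. C6 is controlled by the alkene geometry: in the only rotamer that aligns the C8–O bond with the π system the Z substituent points under the C4a=C8a bond, which places silicon trans to the aryloxy group. The step needs ylide formation to beat cyclopropanation of the vinylsilane, which is helped by the five-membered ring, by the low reactivity of a Z-disubstituted vinylsilane towards carbene addition and by the absence of a hydrogen on C4a for a 1,2-shift. It also needs the [2,3]-shift to beat the [1,2]-shift, which would give a cyclobutene fused to the pyranone and is therefore strained. One equivalent of base and 40 °C are chosen so that the acidic C8–H is not exchanged before the diazo group forms.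

Step 15
Reactants: 30 (5S,6S)-allylsilane
Product: 31 (5S,6S)-5-(ArO)-6-hydroxy-2-(2-phenylethyl)-5,6-dihydro-4H-chromen-4-one
Conditions: KF, KHCO3, 30% H2O2, THF/MeOH, 0 °C to rt
Reagents that add atoms: hydrogen peroxide OO
Why: Tamao oxidation; hydroperoxide adds to the activated alkoxysilane and C6 migrates from silicon to oxygen with retention, so the C6 hydroxyl is trans to the aryloxy group. Allylic and β-oxygenated alkoxysilanes are known substrates, and the weakly basic bicarbonate medium is chosen to hold back elimination.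

Step 16
Reactants: 31 (5S,6S)-allylic alcohol
Product: 32 (5S,6R,7R,8R)-5-(ArO)-7,8-epoxy-6-hydroxy-2-(2-phenylethyl)-5,6,7,8-tetrahydro-4H-chromen-4-one
Conditions: VO(acac)2 (5 mol %), tBuOOH (1.5 equiv), CH2Cl2, 0 °C to rt
Reagents that add atoms: tert-butyl hydroperoxide CC(C)(C)OO
Why: Hydroxyl-directed vanadium-catalysed epoxidation; the alkylperoxo vanadate bound to the C6 hydroxyl delivers oxygen to the C7=C8 bond on the face of that hydroxyl, which sets C7 and C8. The aryloxy group lies on the other face and does not interfere.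

Step 17
Reactants: 32 epoxy alcohol
Product: 33 (5S,6S,7R,8S)-5-(ArO)-6,7,8-trihydroxy-2-(2-phenylethyl)-5,6,7,8-tetrahydro-4H-chromen-4-one
Conditions: HClO4 (0.05 M), THF/H2O, 0 °C to rt
Reagents that add atoms: water O
Why: Acid-catalysed trans opening of the epoxide; water attacks C8, the allylic carbon next to C8a where substitution with inversion is assisted by the adjacent π system, while C7 is flanked by the C6 carbinol. Inversion at C8 gives the 7,8-trans diol with the C8 hydroxyl on the face of the aryloxy group, and protonation of the pyranone carbonyl works against ionisation of the C5–O bond.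

Step 18
Reactants: 33 benzyl-protected triol
Product: 34 (5S,6S,7R,8S)-6,7,8-trihydroxy-5-{[7-hydroxy-4-oxo-2-(2-phenylethyl)-4H-chromen-6-yl]oxy}-2-(2-phenylethyl)-5,6,7,8-tetrahydro-4H-chromen-4-one
Conditions: H2 (1 atm), Pd/C (10%), EtOAc/MeOH, rt
Reagents that add atoms: none
Why: Hydrogenolysis of the aryl benzyl ether under neutral conditions; the chromone double bonds are known to survive these conditions, and the hindered secondary C5 ether is expected to be cleaved far more slowly than the primary benzyl ether.

## Compound list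

1 | 2,4,5-trihydroxyacetophenone | CC(=O)c1cc(O)c(O)cc1O | starting material
2 | benzyl bromide | BrCc1ccccc1 | starting material
3 | 1-[4-(benzyloxy)-2,5-dihydroxyphenyl]ethan-1-one | CC(=O)c1cc(O)c(OCc2ccccc2)cc1O | intermediate
4 | ethyl 3-phenylpropanoate | CCOC(=O)CCc1ccccc1 | starting material
5 | 1-[4-(benzyloxy)-2,5-dihydroxyphenyl]-5-phenylpentane-1,3-dione | O=C(CC(=O)CCc1ccccc1)c1cc(O)c(OCc2ccccc2)cc1O | intermediate
6 | 7-(benzyloxy)-6-hydroxy-2-(2-phenylethyl)-4H-chromen-4-one | O=c1cc(CCc2ccccc2)oc2cc(OCc3ccccc3)c(O)cc12 | intermediate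
7 | 3-phenylpropanoyl chloride | O=C(Cl)CCc1ccccc1 | starting material
8 | 2,2-dimethyl-1,3-dioxane-4,6-dione | CC1(C)OC(=O)CC(=O)O1 | starting material
9 | 5-(1-hydroxy-3-phenylpropylidene)-2,2-dimethyl-1,3-dioxane-4,6-dione | CC1(C)OC(=O)C(=C(O)CCc2ccccc2)C(=O)O1 | intermediate
10 | (E)-4-phenylbut-3-en-2-one | CC(=O)/C=C/c1ccccc1 | starting material
11 | N-[(2Z,4E)-3-chloro-5-phenylpenta-2,4-dien-1-ylidene]-N-methylmethanaminium dichlorophosphate | C[N+](C)=C/C=C(\Cl)/C=C/c1ccccc1.[O-]P(=O)(Cl)Cl | intermediate
12 | (2Z,4E)-3-chloro-5-phenylpenta-2,4-dienal | O=C/C=C(\Cl)/C=C/c1ccccc1 | intermediate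
13 | (2E,4E)-3-(morpholin-4-yl)-5-phenylpenta-2,4-dienal | O=C/C=C(/N1CCOCC1)\C=C\c1ccccc1 | intermediate
14 | 3-oxo-5-phenylpent-1-en-1-one (acylketene) | O=C=CC(=O)CCc1ccccc1 | intermediate
15 | 4-oxo-6-(2-phenylethyl)-2-[(E)-2-phenylethenyl]-4H-pyran-3-carbaldehyde | O=Cc1c(/C=C/c2ccccc2)oc(CCc2ccccc2)cc1=O | intermediate
16 | 3-(dimethoxymethyl)-6-(2-phenylethyl)-2-[(E)-2-phenylethenyl]-4H-pyran-4-one | COC(OC)c1c(/C=C/c2ccccc2)oc(CCc2ccccc2)cc1=O | intermediate
17 | 2-(1,2-dihydroxy-2-phenylethyl)-3-(dimethoxymethyl)-6-(2-phenylethyl)-4H-pyran-4-one (racemic syn diol) | COC(OC)c1c(C(O)C(O)c2ccccc2)oc(CCc2ccccc2)cc1=O | intermediate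
18 | 3-(dimethoxymethyl)-4-oxo-6-(2-phenylethyl)-4H-pyran-2-carbaldehyde | COC(OC)c1c(C=O)oc(CCc2ccccc2)cc1=O | intermediate
19 | ethynylmagnesium bromide | C#C[Mg]Br | starting material
20 | dichlorodimethylsilane | C[Si](C)(Cl)Cl | starting material
21 | chloro(ethynyl)dimethylsilane | C#C[Si](C)(C)Cl | intermediate
22 | ethynyl(dimethyl)(propan-2-yloxy)silane | C#C[Si](C)(C)OC(C)C | intermediate
23 | 3-(dimethoxymethyl)-2-{(1R)-1-hydroxy-3-[dimethyl(propan-2-yloxy)silyl]prop-2-yn-1-yl}-6-(2-phenylethyl)-4H-pyran-4-one | COC(OC)c1c([C@H](O)C#C[Si](C)(C)OC(C)C)oc(CCc2ccccc2)cc1=O | intermediate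
24 | 2-{(1S)-1-{[7-(benzyloxy)-4-oxo-2-(2-phenylethyl)-4H-chromen-6-yl]oxy}-3-[dimethyl(propan-2-yloxy)silyl]prop-2-yn-1-yl}-3-(dimethoxymethyl)-6-(2-phenylethyl)-4H-pyran-4-one | COC(OC)c1c([C@@H](Oc2cc3c(=O)cc(CCc4ccccc4)oc3cc2OCc2ccccc2)C#C[Si](C)(C)OC(C)C)oc(CCc2ccccc2)cc1=O | intermediate
25 | 2-{(1S,2Z)-1-{[7-(benzyloxy)-4-oxo-2-(2-phenylethyl)-4H-chromen-6-yl]oxy}-3-[dimethyl(propan-2-yloxy)silyl]prop-2-en-1-yl}-3-(dimethoxymethyl)-6-(2-phenylethyl)-4H-pyran-4-one | COC(OC)c1c([C@@H](Oc2cc3c(=O)cc(CCc4ccccc4)oc3cc2OCc2ccccc2)/C=C\[Si](C)(C)OC(C)C)oc(CCc2ccccc2)cc1=O | intermediate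
26 | N′-[(E)-(2-{(1S,2Z)-1-{[7-(benzyloxy)-4-oxo-2-(2-phenylethyl)-4H-chromen-6-yl]oxy}-3-[dimethyl(propan-2-yloxy)silyl]prop-2-en-1-yl}-4-oxo-6-(2-phenylethyl)-4H-pyran-3-yl)methylidene]-4-methylbenzenesulfonohydrazide | Cc1ccc(cc1)S(=O)(=O)N/N=C/c1c(oc(CCc2ccccc2)cc1=O)[C@@H](Oc1cc2c(=O)cc(CCc3ccccc3)oc2cc1OCc1ccccc1)/C=C\[Si](C)(C)OC(C)C | intermediate
27 | sodium salt of 26 (N-sodio sulfonylhydrazonide) | [Na+].Cc1ccc(cc1)S(=O)(=O)[N-]/N=C/c1c(oc(CCc2ccccc2)cc1=O)[C@@H](Oc1cc2c(=O)cc(CCc3ccccc3)oc2cc1OCc1ccccc1)/C=C\[Si](C)(C)OC(C)C | intermediate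
28 | 2-{(1S,2Z)-1-{[7-(benzyloxy)-4-oxo-2-(2-phenylethyl)-4H-chromen-6-yl]oxy}-3-[dimethyl(propan-2-yloxy)silyl]prop-2-en-1-yl}-3-(diazomethyl)-6-(2-phenylethyl)-4H-pyran-4-one | [N-]=[N+]=Cc1c(oc(CCc2ccccc2)cc1=O)[C@@H](Oc1cc2c(=O)cc(CCc3ccccc3)oc2cc1OCc1ccccc1)/C=C\[Si](C)(C)OC(C)C | intermediate
29 | cyclic O-aryl oxonium ylide: furo[3,4-b]pyran-4-one in which O6′ bridges the C5 carbanion and C8, with C8 bearing the (Z)-2-silylethenyl group (C8 configuration unchanged) | O=c1cc(CCc2ccccc2)oc2c1[CH-][O+](c1cc3c(=O)cc(CCc4ccccc4)oc3cc1OCc1ccccc1)[C@H]2/C=C\[Si](C)(C)OC(C)C | intermediate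
30 | (5S,6S)-5-{[7-(benzyloxy)-4-oxo-2-(2-phenylethyl)-4H-chromen-6-yl]oxy}-6-[dimethyl(propan-2-yloxy)silyl]-2-(2-phenylethyl)-5,6-dihydro-4H-chromen-4-one | O=c1cc(CCc2ccccc2)oc2c1[C@H](Oc1cc3c(=O)cc(CCc4ccccc4)oc3cc1OCc1ccccc1)[C@@H]([Si](C)(C)OC(C)C)C=C2 | intermediate
31 | (5S,6S)-5-{[7-(benzyloxy)-4-oxo-2-(2-phenylethyl)-4H-chromen-6-yl]oxy}-6-hydroxy-2-(2-phenylethyl)-5,6-dihydro-4H-chromen-4-one | O=c1cc(CCc2ccccc2)oc2c1[C@H](Oc1cc3c(=O)cc(CCc4ccccc4)oc3cc1OCc1ccccc1)[C@@H](O)C=C2 | intermediate
32 | (5S,6R,7R,8R)-5-{[7-(benzyloxy)-4-oxo-2-(2-phenylethyl)-4H-chromen-6-yl]oxy}-7,8-epoxy-6-hydroxy-2-(2-phenylethyl)-5,6,7,8-tetrahydro-4H-chromen-4-one (epoxide on the face of the 6-hydroxyl) | O=c1cc(CCc2ccccc2)oc2c1[C@H](Oc1cc3c(=O)cc(CCc4ccccc4)oc3cc1OCc1ccccc1)[C@@H](O)[C@H]1O[C@@H]21 | intermediate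
33 | (5S,6S,7R,8S)-5-{[7-(benzyloxy)-4-oxo-2-(2-phenylethyl)-4H-chromen-6-yl]oxy}-6,7,8-trihydroxy-2-(2-phenylethyl)-5,6,7,8-tetrahydro-4H-chromen-4-one | O=c1cc(CCc2ccccc2)oc2c1[C@H](Oc1cc3c(=O)cc(CCc4ccccc4)oc3cc1OCc1ccccc1)[C@@H](O)[C@@H](O)[C@@H]2O | intermediate
34 | (5S,6S,7R,8S)-6,7,8-trihydroxy-5-{[7-hydroxy-4-oxo-2-(2-phenylethyl)-4H-chromen-6-yl]oxy}-2-(2-phenylethyl)-5,6,7,8-tetrahydro-4H-chromen-4-one | O=c1cc(CCc2ccccc2)oc2c1[C@H](Oc1cc3c(=O)cc(CCc4ccccc4)oc3cc1O)[C@@H](O)[C@@H](O)[C@@H]2O | target

## Step count and least certain steps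

Total step count: 18. Longest linear sequence: 14 steps (steps 4 to 8 and 10 to 18, from 10).

**Step 14 (key step).**
- What may go wrong:
  - The carbene may add to the vinylsilane (cyclopropanation), or the vinyl diazo unit of 28 may close to a pyrazole, before the weakly basic aryl ether oxygen is engaged.
  - The ylide may collapse by C8–O heterolysis and unselective recombination or by a [1,2]-shift, with loss of the stereochemical relay.
  - The silyl group has to sit under the C4a=C8a bond in the transition state, and this compression may raise the barrier of the [2,3]-shift above that of the side paths.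
  - Base-induced exchange of the acidic C8–H before diazo formation would erode the configuration that is to be transferred.
- Fallback (known chemistry, oxygen transfer given up), from 15 and 6, returning at 33:
  - The free C5 aldehyde of 15 is alkynylated with ethynyltrimethylsilane under the conditions of step 10 to the C5 (R)-propargylic alcohol F1.
  - Mitsunobu reaction with 6 gives the C5 aryl ether F2 with inversion.
  - Lemieux–Johnson cleavage of the styryl group gives the C8 aldehyde F3.
  - A second catalyst-controlled alkynylation gives the C8 (S)-propargylic alcohol F4.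
  - K2CO3 in MeOH removes both trimethylsilyl groups to give the diyne F5.
  - Lindlar semihydrogenation gives the diene F6.
  - Ring-closing metathesis with the second-generation Grubbs catalyst closes C6=C7 and gives the cis-5-aryloxy-8-hydroxy-5,8-dihydrochromone F7.
  - OsO4 with N-methylmorpholine N-oxide adds the 6,7-diol anti to both allylic oxygens and gives 33.

**Step 15.**
- What may go wrong: attack of fluoride or hydroperoxide at silicon can end in anti elimination of silicon and the β-aryloxy group, or in cleavage of the C6–Si bond towards the extended enolate. Both paths lead to aromatisation of the carbocycle instead of migration of C6 to oxygen.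
- Fallback, from 30, returning at 33: the allylsilane is used in its own sense.
  - Dimethyldioxirane in acetone at −20 °C epoxidises C7=C8 anti to silicon and gives the epoxysilane F8.
  - Buffered Bu4NF triggers the anti elimination of silicon and the C7–O bond (Peterson-type) to give the same 5,8-dihydrochromone F7.
  - OsO4 with N-methylmorpholine N-oxide then gives 33 as above.
- The weak point of this fallback is that the pseudoaxial aryloxy group may shield the face anti to silicon.

**Step 6.**
- What may go wrong: the push-pull enamine may be too weak a nucleophile, or the morpholine set free may consume the acylketene faster than the annulation proceeds.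
- Fallback, from 13, returning at 15:
  - 13 is C-acylated (Et3N, toluene, 0 °C) with 5-phenylpent-2-ynoyl chloride F10, made from the purchasable acid with oxalyl chloride, to give the acylated enaminal F11.
  - Aqueous HCl in THF then hydrates the ynone to the enol, which closes onto the amine-bearing carbon with loss of morpholine and gives 15.

**Step 17.**
- What may go wrong: water may attack C7 instead of C8, which gives the diastereomeric diol, or the acid may ionise the C5–O bond.
- Fallback, from 32, returning at 33:
  - Ti(OiPr)4 (1.5 equiv) and benzoic acid in CH2Cl2 open the 2,3-epoxy alcohol unit (C6 hydroxyl, C7, C8) at the distal carbon C8 with inversion and give the 8-O-benzoate F9.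
  - K2CO3 in MeOH at 0 °C removes the benzoate.

**Step 10.**
- What may go wrong: the very electrophilic aldehyde may react through an unselective background addition, or the neighbouring acetal may bind zinc and lower the facial selectivity.
- Fallback, from 18, returning at 23:
  - The lithium acetylide of 22 (LiN(SiMe3)2, THF, −78 °C) adds to give the racemic propargylic alcohol F12.
  - MnO2 oxidises it to the ynone F13.
  - Corey–Bakshi–Shibata reduction with catecholborane, using the catalyst antipode that gives the (1R) alcohol, returns 23.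

## Further compounds

F1 | step 14 | 3-[(1R)-1-hydroxy-3-(trimethylsilyl)prop-2-yn-1-yl]-6-(2-phenylethyl)-2-[(E)-2-phenylethenyl]-4H-pyran-4-one | O=c1cc(CCc2ccccc2)oc(/C=C/c2ccccc2)c1[C@@H](O)C#C[Si](C)(C)C
F2 | step 14 | 3-[(1S)-1-{[7-(benzyloxy)-4-oxo-2-(2-phenylethyl)-4H-chromen-6-yl]oxy}-3-(trimethylsilyl)prop-2-yn-1-yl]-6-(2-phenylethyl)-2-[(E)-2-phenylethenyl]-4H-pyran-4-one | O=c1cc(CCc2ccccc2)oc(/C=C/c2ccccc2)c1[C@H](Oc1cc3c(=O)cc(CCc4ccccc4)oc3cc1OCc1ccccc1)C#C[Si](C)(C)C
F3 | step 14 | 3-[(1S)-1-{[7-(benzyloxy)-4-oxo-2-(2-phenylethyl)-4H-chromen-6-yl]oxy}-3-(trimethylsilyl)prop-2-yn-1-yl]-4-oxo-6-(2-phenylethyl)-4H-pyran-2-carbaldehyde | O=Cc1oc(CCc2ccccc2)cc(=O)c1[C@H](Oc1cc3c(=O)cc(CCc4ccccc4)oc3cc1OCc1ccccc1)C#C[Si](C)(C)C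
F4 | step 14 | 3-[(1S)-1-{[7-(benzyloxy)-4-oxo-2-(2-phenylethyl)-4H-chromen-6-yl]oxy}-3-(trimethylsilyl)prop-2-yn-1-yl]-2-[(1S)-1-hydroxy-3-(trimethylsilyl)prop-2-yn-1-yl]-6-(2-phenylethyl)-4H-pyran-4-one | O[C@@H](C#C[Si](C)(C)C)c1oc(CCc2ccccc2)cc(=O)c1[C@H](Oc1cc3c(=O)cc(CCc4ccccc4)oc3cc1OCc1ccccc1)C#C[Si](C)(C)C
F5 | step 14 | 3-[(1R)-1-{[7-(benzyloxy)-4-oxo-2-(2-phenylethyl)-4H-chromen-6-yl]oxy}prop-2-yn-1-yl]-2-[(1S)-1-hydroxyprop-2-yn-1-yl]-6-(2-phenylethyl)-4H-pyran-4-one | O[C@@H](C#C)c1oc(CCc2ccccc2)cc(=O)c1[C@H](Oc1cc3c(=O)cc(CCc4ccccc4)oc3cc1OCc1ccccc1)C#C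
F6 | step 14 | 3-[(1R)-1-{[7-(benzyloxy)-4-oxo-2-(2-phenylethyl)-4H-chromen-6-yl]oxy}prop-2-en-1-yl]-2-[(1S)-1-hydroxyprop-2-en-1-yl]-6-(2-phenylethyl)-4H-pyran-4-one | O[C@@H](C=C)c1oc(CCc2ccccc2)cc(=O)c1[C@H](Oc1cc3c(=O)cc(CCc4ccccc4)oc3cc1OCc1ccccc1)C=C
F7 | step 14 | (5R,8S)-5-{[7-(benzyloxy)-4-oxo-2-(2-phenylethyl)-4H-chromen-6-yl]oxy}-8-hydroxy-2-(2-phenylethyl)-5,8-dihydro-4H-chromen-4-one (5,8-cis) | O=c1cc(CCc2ccccc2)oc2c1[C@H](Oc1cc3c(=O)cc(CCc4ccccc4)oc3cc1OCc1ccccc1)C=C[C@@H]2O
F8 | step 15 | (5S,6R,7R,8S)-5-{[7-(benzyloxy)-4-oxo-2-(2-phenylethyl)-4H-chromen-6-yl]oxy}-6-[dimethyl(propan-2-yloxy)silyl]-7,8-epoxy-2-(2-phenylethyl)-5,6,7,8-tetrahydro-4H-chromen-4-one (epoxide anti to silicon) | O=c1cc(CCc2ccccc2)oc2c1[C@H](Oc1cc3c(=O)cc(CCc4ccccc4)oc3cc1OCc1ccccc1)[C@@H]([Si](C)(C)OC(C)C)[C@@H]1O[C@H]21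
F9 | step 17 | (5S,6S,7R,8S)-5-{[7-(benzyloxy)-4-oxo-2-(2-phenylethyl)-4H-chromen-6-yl]oxy}-6,7-dihydroxy-4-oxo-2-(2-phenylethyl)-5,6,7,8-tetrahydro-4H-chromen-8-yl benzoate | O=c1cc(CCc2ccccc2)oc2c1[C@H](Oc1cc3c(=O)cc(CCc4ccccc4)oc3cc1OCc1ccccc1)[C@@H](O)[C@@H](O)[C@@H]2OC(=O)c1ccccc1
F10 | step 6 | 5-phenylpent-2-ynoyl chloride | O=C(Cl)C#CCCc1ccccc1
F11 | step 6 | 2-[(2E)-1-(morpholin-4-yl)-3-phenylprop-2-en-1-ylidene]-3-oxo-7-phenylhept-4-ynal | O=CC(C(=O)C#CCCc1ccccc1)=C(/C=C/c1ccccc1)N1CCOCC1
F12 | step 10 | 3-(dimethoxymethyl)-2-{1-hydroxy-3-[dimethyl(propan-2-yloxy)silyl]prop-2-yn-1-yl}-6-(2-phenylethyl)-4H-pyran-4-one (racemate) | COC(OC)c1c(C(O)C#C[Si](C)(C)OC(C)C)oc(CCc2ccccc2)cc1=O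
F13 | step 10 | 3-(dimethoxymethyl)-2-{3-[dimethyl(propan-2-yloxy)silyl]prop-2-ynoyl}-6-(2-phenylethyl)-4H-pyran-4-one | COC(OC)c1c(C(=O)C#C[Si](C)(C)OC(C)C)oc(CCc2ccccc2)cc1=O
A1 | alternative 1 | target protected as 6,7-acetonide and 8-O-methoxymethyl ether, 7′-hydroxyl free | O=c1cc(CCc2ccccc2)oc2c1[C@H](Oc1cc3c(=O)cc(CCc4ccccc4)oc3cc1O)[C@@H](OC(C)(C)O3)[C@@H]3[C@@H]2OCOC
A2 | alternative 2 | spiro quinone monoketal (ring A as 8-oxocyclohexadiene, C5 spiro to the benzodioxole of the aromatic unit) | O=C1C=CC2(Oc3cc4c(=O)cc(CCc5ccccc5)oc4cc3O2)c2c1oc(CCc1ccccc1)cc2=O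
A3 | alternative 3 | target protected as 6,7-acetonide and 8,7′-bis(methoxymethyl) ether | O=c1cc(CCc2ccccc2)oc2c1[C@H](Oc1cc3c(=O)cc(CCc4ccccc4)oc3cc1OCOC)[C@@H](OC(C)(C)O3)[C@@H]3[C@@H]2OCOC
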